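## Retrosynthetic overview

- Sigmoidin D ⇐ its tris-TIPS ether by one global desilylation; the secondary alcohol is never protected.
- Ring C is cut at C3–C4 and C2–O1 in one operation: an aroyl radical from a ring-A salicylaldehyde adds to a ring-B styrene, and copper-mediated, ligand-controlled C–O closure sets C2 (ring C is formed last).
- Ring-A aldehyde ⇐ resorcinol: silylation, meta C–H borylation/oxidation (third oxygen), ortho-formylation.
- Ring-B styrene ⇐ catechol + 3-chloro-3-methylbut-1-yne: propargyl Claisen builds the dimethylpyran ring first, Jacobsen epoxidation/hydride opening sets the carbinol centre, C–H borylation/vinylation adds the vinyl group.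

Assumption: the descriptors read from the SMILES are 2S at the flavanone carbon and 3S at the chromanol carbon; "C2, C3, C4, O1" refer to ring C, and chroman locants to the dimethylchroman unit.

## Route

Step 1
Reactants: 1 resorcinol (benzene-1,3-diol)
Product: 2 1,3-bis(triisopropylsilyloxy)benzene
Conditions: TIPSCl (2.3 equiv), imidazole (5 equiv), DMF, rt
Reagents that add atoms: chlorotriisopropylsilane (TIPSCl), CC(C)[Si](Cl)(C(C)C)C(C)C
Why: Imidazole-promoted O-silylation of both phenols; the bulky TIPS ethers leave only C5–H sterically open for the next step, tolerate base, hydride and oxygen radicals, and all come off together at the end.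

Step 2
Reactants: 2 1,3-bis(triisopropylsilyloxy)benzene
Product: 4 3,5-bis(triisopropylsilyloxy)phenol, via arylboronic ester 3 (not isolated)
Conditions: [Ir(OMe)(cod)]2 (1.5 mol %), 4,4'-di-tert-butyl-2,2'-bipyridine (3 mol %), B2pin2 (0.6 equiv), cyclohexane, 80 °C; then Oxone (2KHSO5·KHSO4·K2SO4), acetone/H2O, 0 °C to rt, same pot
Reagents that add atoms: bis(pinacolato)diboron, CC1(C)OB(OC1(C)C)B1OC(C)(C)C(C)(C)O1 (its boryl group is present only in 3); Oxone, reacting as potassium peroxymonosulfate, [K+].[O-]S(=O)(=O)OO (delivers the phenol oxygen)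
Why: Iridium-catalysed aromatic C–H borylation is sterically controlled and takes the only C–H without an ortho substituent (C5, meta to both silyloxy groups), and Oxone oxidation of the C–B bond in the same pot installs the third ring-A oxygen (one-pot C–H borylation/oxidation).

Step 3
Reactants: 4 3,5-bis(triisopropylsilyloxy)phenol; 5 formaldehyde (used as paraformaldehyde)
Product: 6 2-hydroxy-4,6-bis(triisopropylsilyloxy)benzaldehyde
Conditions: MgCl2 (2 equiv), Et3N (4 equiv), (CH2O)n (6 equiv), MeCN, 80 °C
Reagents that add atoms: none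
Why: Magnesium-mediated ortho-formylation (Casnati–Skattebøl): the magnesium phenoxide delivers formaldehyde only ortho to the free OH (both ortho sites are equivalent, the para site lies between two TIPS groups), and a second formaldehyde oxidises the benzylic alkoxide by hydride transfer.

Step 4
Reactants: 7 catechol (benzene-1,2-diol)
Product: 8 2-(triisopropylsilyloxy)phenol
Conditions: 7 (3 equiv), TIPSCl (1 equiv), imidazole (1.5 equiv), CH2Cl2/DMF, 0 °C to rt; excess catechol removed by water wash
Reagents that add atoms: chlorotriisopropylsilane (TIPSCl), CC(C)[Si](Cl)(C(C)C)C(C)C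
Why: Statistical mono-silylation with catechol in excess masks the oxygen that becomes the free 8-OH of the chroman and leaves the other phenol for ring construction.

Step 5
Reactants: 8 2-(triisopropylsilyloxy)phenol; 9 3-chloro-3-methylbut-1-yne
Product: 11 2,2-dimethyl-8-(triisopropylsilyloxy)-2H-chromene, via aryl propargyl ether 10 (not isolated)
Conditions: 9 (1.5 equiv), DBU (1.6 equiv), CuCl2·2H2O (1 mol %), MeCN, 0 °C; aqueous wash, then crude ether in o-xylene, 140 °C
Reagents that add atoms: none
Why: Copper-catalysed O-alkylation with the tertiary propargylic chloride, then thermal aryl propargyl Claisen rearrangement, 1,5-hydrogen shift and oxa-6π electrocyclisation at the only free ortho position, forms the dimethylpyran ring.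

Step 6
Reactants: 11 2,2-dimethyl-8-(triisopropylsilyloxy)-2H-chromene
Product: 12 (3S,4S)-3,4-epoxy-2,2-dimethyl-8-(triisopropylsilyloxy)chroman (cis-fused oxirane)
Conditions: (S,S)-N,N'-bis(3,5-di-tert-butylsalicylidene)-1,2-cyclohexanediaminomanganese chloride (5 mol %), N-methylmorpholine N-oxide (5 equiv), mCPBA (2 equiv), CH2Cl2, −78 °C
Reagents that add atoms: 3-chloroperbenzoic acid (mCPBA), OOC(=O)c1cccc(Cl)c1
Why: Jacobsen–Katsuki epoxidation, for which 2,2-dimethylchromenes are the benchmark cis-alkenes (typically above 95% ee); the (S,S)-catalyst gives the (3S,4S)-oxirane (same facial sense as its (1S,2R)-indene oxide), so the carbinol stereocentre is set here by catalyst control.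

Step 7
Reactants: 12 (3S,4S)-3,4-epoxy-2,2-dimethyl-8-(triisopropylsilyloxy)chroman
Product: 13 (3S)-2,2-dimethyl-8-(triisopropylsilyloxy)chroman-3-ol
Conditions: LiAlH4 (1 equiv), THF, 0 °C to rt; H2O/NaOH work-up
Reagents that add atoms: none
Why: Hydride SN2 opening of the aryl oxirane occurs at benzylic C4, which is also the less hindered carbon (C3 is neopentylic), so the C3–O bond is untouched and the (3S)-alcohol forms with retention.

Step 8
Reactants: 13 (3S)-2,2-dimethyl-8-(triisopropylsilyloxy)chroman-3-ol; 14 vinyl bromide (bromoethene)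
Product: 16 (3S)-6-ethenyl-2,2-dimethyl-8-(triisopropylsilyloxy)chroman-3-ol, via C6 boronic ester 15 (not isolated)
Conditions: [Ir(OMe)(cod)]2 (2 mol %), 4,4'-di-tert-butyl-2,2'-bipyridine (4 mol %), B2pin2 (1.5 equiv), THF, 80 °C; then Pd(dppf)Cl2 (5 mol %), K3PO4 (3 M aq), 14 (1 M in THF, 3 equiv), 60 °C, sealed tube
Reagents that add atoms: bis(pinacolato)diboron, CC1(C)OB(OC1(C)C)B1OC(C)(C)C(C)(C)O1 (its boryl group is present only in 15)
Why: Sterically controlled iridium-catalysed C–H borylation can occur only at C6 (C5 is ortho to the ring CH2, C7 is ortho to OTIPS; the alcohol is masked in situ as its O-Bpin ester), and Suzuki–Miyaura coupling of the crude boronic ester with vinyl bromide in the same pot gives the styrene.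

Step 9
Reactants: 6 2-hydroxy-4,6-bis(triisopropylsilyloxy)benzaldehyde (1.5 equiv); 16 (3S)-6-ethenyl-2,2-dimethyl-8-(triisopropylsilyloxy)chroman-3-ol
Product: 17 (2S)-2-[(3S)-3-hydroxy-2,2-dimethyl-8-(triisopropylsilyloxy)chroman-6-yl]-5,7-bis(triisopropylsilyloxy)chroman-4-one
Conditions: Cu(MeCN)4PF6 (10 mol %), 2,2'-(propane-2,2-diyl)bis[(4S)-4-tert-butyl-4,5-dihydrooxazole] (12 mol %), tert-butyl perbenzoate (1.5 equiv, slow addition), PhCl, 40 °C, Ar
Reagents that add atoms: none
Why: Proposed new method: an enantioselective radical acyl-oxygenation annulation (formal [4+2] of a salicylaldehyde with a styrene) in which monovalent copper reduces the perester to tert-butoxyl radical and divalent copper benzoate, the tert-butoxyl radical abstracts the formyl hydrogen of 6 (the fastest hydrogen-atom transfer on offer), the nucleophilic aroyl radical adds to the terminal carbon of styrene 16 to forge C3–C4, and the resulting benzylic radical is captured by the bis(oxazoline)-bound divalent copper already chelated by the ortho-phenoxide and ketone of the same molecule, so that C–O reductive elimination from trivalent copper closes ring C and sets C2 under ligand control (the remote carbinol centre exerts no bias, and the ligand antipode that gives 2S is fixed in the first run by CD and chiral HPLC); the closest known reaction types are the copper/peroxide oxidative acylation of styrenes with aldehydes (acyl radical addition, normally ending in the chalcone) and copper/bis(oxazoline) enantioselective radical-relay C–O bond formation (Kharasch–Sosnovsky oxidation, radical oxyfunctionalisation of styrenes by tethered O–H nucleophiles).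

Step 10
Reactants: 17 (2S)-2-[(3S)-3-hydroxy-2,2-dimethyl-8-(triisopropylsilyloxy)chroman-6-yl]-5,7-bis(triisopropylsilyloxy)chroman-4-one
Product: 18 sigmoidin D, (2S)-2-[(3S)-3,8-dihydroxy-2,2-dimethylchroman-6-yl]-5,7-dihydroxychroman-4-one
Conditions: HF·pyridine, pyridine/THF, 0 °C to rt
Reagents that add atoms: none
Why: Fluoride cleaves the three aryl Si–O bonds (driven by Si–F bond formation) under acidic conditions that cannot open the flavanone by retro-oxa-Michael reaction, so neither stereocentre is touched.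

## Compound list

1 | resorcinol | Oc1cccc(O)c1 | starting material
2 | 1,3-bis(triisopropylsilyloxy)benzene | CC(C)[Si](Oc1cccc(O[Si](C(C)C)(C(C)C)C(C)C)c1)(C(C)C)C(C)C | intermediate
3 | 2-[3,5-bis(triisopropylsilyloxy)phenyl]-4,4,5,5-tetramethyl-1,3,2-dioxaborolane | CC(C)[Si](Oc1cc(O[Si](C(C)C)(C(C)C)C(C)C)cc(c1)B1OC(C)(C)C(C)(C)O1)(C(C)C)C(C)C | intermediate
4 | 3,5-bis(triisopropylsilyloxy)phenol | CC(C)[Si](Oc1cc(O)cc(O[Si](C(C)C)(C(C)C)C(C)C)c1)(C(C)C)C(C)C | intermediate
5 | formaldehyde (as paraformaldehyde) | C=O | starting material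
6 | 2-hydroxy-4,6-bis(triisopropylsilyloxy)benzaldehyde | O=Cc1c(O)cc(O[Si](C(C)C)(C(C)C)C(C)C)cc1O[Si](C(C)C)(C(C)C)C(C)C | intermediate
7 | catechol | Oc1ccccc1O | starting material
8 | 2-(triisopropylsilyloxy)phenol | CC(C)[Si](Oc1ccccc1O)(C(C)C)C(C)C | intermediate
9 | 3-chloro-3-methylbut-1-yne | C#CC(C)(C)Cl | starting material
10 | triisopropyl[2-(2-methylbut-3-yn-2-yloxy)phenoxy]silane | C#CC(C)(C)Oc1ccccc1O[Si](C(C)C)(C(C)C)C(C)C | intermediate
11 | 2,2-dimethyl-8-(triisopropylsilyloxy)-2H-chromene | CC1(C)C=Cc2cccc(O[Si](C(C)C)(C(C)C)C(C)C)c2O1 | intermediate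
12 | (3S,4S)-3,4-epoxy-2,2-dimethyl-8-(triisopropylsilyloxy)chroman | CC1(C)Oc2c(O[Si](C(C)C)(C(C)C)C(C)C)cccc2[C@@H]3O[C@H]13 | intermediate
13 | (3S)-2,2-dimethyl-8-(triisopropylsilyloxy)chroman-3-ol | CC1(C)Oc2c(O[Si](C(C)C)(C(C)C)C(C)C)cccc2C[C@@H]1O | intermediate
14 | vinyl bromide | C=CBr | starting material
15 | (3S)-2,2-dimethyl-6-(4,4,5,5-tetramethyl-1,3,2-dioxaborolan-2-yl)-8-(triisopropylsilyloxy)chroman-3-ol | CC1(C)Oc2c(O[Si](C(C)C)(C(C)C)C(C)C)cc(B3OC(C)(C)C(C)(C)O3)cc2C[C@@H]1O | intermediate
16 | (3S)-6-ethenyl-2,2-dimethyl-8-(triisopropylsilyloxy)chroman-3-ol | CC1(C)Oc2c(O[Si](C(C)C)(C(C)C)C(C)C)cc(C=C)cc2C[C@@H]1O | intermediate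
17 | (2S)-2-[(3S)-3-hydroxy-2,2-dimethyl-8-(triisopropylsilyloxy)chroman-6-yl]-5,7-bis(triisopropylsilyloxy)chroman-4-one | CC1(C)Oc2c(O[Si](C(C)C)(C(C)C)C(C)C)cc([C@@H]3CC(=O)c4c(O[Si](C(C)C)(C(C)C)C(C)C)cc(O[Si](C(C)C)(C(C)C)C(C)C)cc4O3)cc2C[C@@H]1O | intermediate
18 | sigmoidin D | CC1(C)Oc2c(O)cc([C@@H]3CC(=O)c4c(O)cc(O)cc4O3)cc2C[C@@H]1O | target

## Step count and risk

Total step count: 10. Longest linear sequence: 7 steps (steps 4 to 10, from catechol); the ring-A branch (steps 1 to 3) joins at step 9.

**Step 9 (most likely to fail).** The para-alkoxybenzyl radical is easily oxidised by divalent copper to a free cation, which would close ring C without ligand control and erode the selectivity at C2. The tert-butoxyl radical may also attack the chroman CH2 or carbinol C–H, and the aroyl radical may be over-oxidised. The fallback sets out from 4 and 16 and returns at 17. Phenol 4 is acylated with acryloyl chloride (Et3N, CH2Cl2, 0 °C) to give 3,5-bis(triisopropylsilyloxy)phenyl prop-2-enoate F1. Cross-metathesis of this acrylate with styrene 16 (second-generation Grubbs catalyst, (H2IMes)(PCy3)Cl2Ru=CHPh, CH2Cl2, 40 °C) gives the (E)-cinnamate ester F2. Photo-Fries rearrangement (300 nm, degassed benzene) moves the acyl group from oxygen to the ortho carbon within a caged phenoxyl/acyl radical pair, the para site being blocked by two TIPS groups, and gives the 2'-hydroxychalcone F3. Ring closure by oxa-Michael addition under a quinine- or quinidine-derived bifunctional thiourea (toluene, rt; the pseudoenantiomer that delivers 2S) then gives 17. The two C2 epimers are diastereomers, so the minor one can be removed by preparative HPLC and recycled through F3 with a trace of DBU.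

**Step 8.** Borylation may be slowed by the free alcohol or give some C7 isomer, and the coupling with volatile vinyl bromide may stall. The fallback sets out from 8 and returns at 16, placing the halogen before the pyran ring is made. NBS (MeCN, −20 °C) brominates para to the free hydroxyl to give 4-bromo-2-(triisopropylsilyloxy)phenol F4. The conditions of steps 5 to 7 then give in turn the aryl propargyl ether F5 (not isolated), 6-bromo-2,2-dimethyl-8-(triisopropylsilyloxy)-2H-chromene F6, its (3S,4S)-epoxide F7 and (3S)-6-bromo-2,2-dimethyl-8-(triisopropylsilyloxy)chroman-3-ol F8. Suzuki–Miyaura coupling of this bromide with potassium vinyltrifluoroborate (Pd(dppf)Cl2, Cs2CO3, THF/H2O, 80 °C) gives 16.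

**Step 5.** O-alkylation of the hindered ortho-silyloxyphenol with a tertiary chloride may lose out to elimination of 9 or to silyl loss. The fallback sets out from 8 and returns at 11 by an ortho-quinone methide route instead of a Claisen route. Phenol 8 is condensed with 3-methylbut-2-enal and phenylboronic acid (propionic acid cat., toluene, reflux, water removal) to give 4-(2-methylprop-1-en-1-yl)-2-phenyl-8-(triisopropylsilyloxy)-4H-1,3,2-benzodioxaborinine F9. On continued heating this fragments to the ortho-quinone methide, which closes by oxa-6π electrocyclisation to 11.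

## Further compounds

F1 | step 9 | 3,5-bis(triisopropylsilyloxy)phenyl prop-2-enoate | C=CC(=O)Oc1cc(O[Si](C(C)C)(C(C)C)C(C)C)cc(O[Si](C(C)C)(C(C)C)C(C)C)c1
F2 | step 9 | 3,5-bis(triisopropylsilyloxy)phenyl (2E)-3-[(3S)-3-hydroxy-2,2-dimethyl-8-(triisopropylsilyloxy)chroman-6-yl]prop-2-enoate | CC1(C)Oc2c(O[Si](C(C)C)(C(C)C)C(C)C)cc(/C=C/C(=O)Oc3cc(O[Si](C(C)C)(C(C)C)C(C)C)cc(O[Si](C(C)C)(C(C)C)C(C)C)c3)cc2C[C@@H]1O
F3 | step 9 | (2E)-1-[2-hydroxy-4,6-bis(triisopropylsilyloxy)phenyl]-3-[(3S)-3-hydroxy-2,2-dimethyl-8-(triisopropylsilyloxy)chroman-6-yl]prop-2-en-1-one | CC1(C)Oc2c(O[Si](C(C)C)(C(C)C)C(C)C)cc(/C=C/C(=O)c3c(O)cc(O[Si](C(C)C)(C(C)C)C(C)C)cc3O[Si](C(C)C)(C(C)C)C(C)C)cc2C[C@@H]1O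
F4 | step 8 | 4-bromo-2-(triisopropylsilyloxy)phenol | Oc1ccc(Br)cc1O[Si](C(C)C)(C(C)C)C(C)C
F5 | step 8 | [5-bromo-2-(2-methylbut-3-yn-2-yloxy)phenoxy]triisopropylsilane | C#CC(C)(C)Oc1ccc(Br)cc1O[Si](C(C)C)(C(C)C)C(C)C
F6 | step 8 | 6-bromo-2,2-dimethyl-8-(triisopropylsilyloxy)-2H-chromene | CC1(C)C=Cc2cc(Br)cc(O[Si](C(C)C)(C(C)C)C(C)C)c2O1
F7 | step 8 | (3S,4S)-6-bromo-3,4-epoxy-2,2-dimethyl-8-(triisopropylsilyloxy)chroman | CC1(C)Oc2c(O[Si](C(C)C)(C(C)C)C(C)C)cc(Br)cc2[C@@H]3O[C@H]13
F8 | step 8 | (3S)-6-bromo-2,2-dimethyl-8-(triisopropylsilyloxy)chroman-3-ol | CC1(C)Oc2c(O[Si](C(C)C)(C(C)C)C(C)C)cc(Br)cc2C[C@@H]1O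
F9 | step 5 | 4-(2-methylprop-1-en-1-yl)-2-phenyl-8-(triisopropylsilyloxy)-4H-1,3,2-benzodioxaborinine | CC(C)=CC1OB(c2ccccc2)Oc2c(O[Si](C(C)C)(C(C)C)C(C)C)cccc12
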